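the same everywhere: precatalyst 90 µM
- beta: left-handed substrate 0.18 M; right-handed substrate 0.18 M; partner 0.27 M; run made earlier
- delta: left-handed substrate 0.18 M; right-handed substrate 0.18 M; partner 0.41 M; run made earlier
- eta: left-handed substrate 0.36 M; right-handed substrate 0.36 M; partner 0.54 M; run made earlier
- flask: left-handed substrate 0.18 M; right-handed substrate 0.18 M; partner 0.540 M; time 25 min

| run | time / min | left-handed product / % | right-handed product / % |
|---|---|---|---|
| beta | 1.50 | 0.4 | 0.1 |
| beta | 5.00 | 4.1 | 0.5 |
| beta | 8.00 | 7.2 | 0 |
| beta | 15.0 | 17.2 | 1.6 |
| beta | 20.0 | 22.8 | 0.7 |
| beta | 25.0 | 27.6 | 1.4 |
| delta | 2.00 | 1.5 | 0 |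
| delta | 3.00 | 3.0 | 0 |
| delta | 6.00 | 9.6 | 0.6 |
| delta | 10.0 | 18.0 | 0.8 |
| delta | 15.0 | 27.1 | 1.0 |
| delta | 25.0 | 37.4 | 2.4 |
| eta | 5.00 | 10.3 | 0.8 |
| eta | 10.0 | 23.2 | 1.5 |
| eta | 15.0 | 30.8 | 1.4 |
| eta | 20.0 | 35.7 | 2.1 |
| eta | 25.0 | 39.5 | 2.7 |

(readings scatter by 0.3 percentage points)

- catalyst is single-handed; left-handed substrate and right-handed substrate are mirror images of each other, charged as a racemate, each of them at the stated concentration
- an excess is below zero if the other one leads

- excess of left-handed product over right-handed product in the product at 30 s
- excess of left-handed product over right-handed product in the product at 25 min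
- part of the left-handed substrate and right-handed substrate charged together that has reacted at 25 min

One number came out alike at the end of the earlier runs, so I built my reply to your quick question on it: the last eta readings gave 28.1 for the selectivity factor s, which I defined as the logarithm of the fraction left of the left-handed substrate over the logarithm of the fraction left of the right-handed substrate, each fraction being its own charge less its product, and the last beta and delta readings gave 28.3 and 28.0, though a scatter of 0.3 percentage points sat on a right-handed reading of just 2.7%.

You suspected that the flask, with a partner charge 1.50 times that of the two substrates together against 0.750 in beta and 1.14 in delta, would sharpen the excess, but I took both substrates to meet the same catalyst and partner at each moment, so on that assumption the slow start and the partner dropped out of the ratio and moved a flask along one curve, on which the right-handed fraction left is the left-handed fraction left raised to the power one over s.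

Near the start of that curve, at 30 s, I put the excess at 93.1%. The forecast, which called the selectivity “independent of partner and concentration”, gave excesses of 93% at 30 s and 85% at 25 min, with 46.8% reacted. Its figures left 13.4% of the left-handed charge at 25 min, and I borrowed that and computed the small term, right-handed product at 3.45% of both substrates charged, which gave an excess of 85.2%, no separate estimate since the left-handed fraction was the forecast's. What deserved watching was the pair of product readings, which on my assumption stayed on that curve.

The flask gave excesses of 92.8% at 30 s and 84.6% at 25 min, with 47.0% reacted.

    partner + catalyst + left-handed substrate → catalyst + left-handed product (k = 2600 L² mol⁻² min⁻¹)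
    partner + catalyst + right-handed substrate → catalyst + right-handed product (k = 97.0 L² mol⁻² min⁻¹)
    partner + precatalyst → catalyst + spent reagent (k = 0.440 L mol⁻¹ min⁻¹)
    partner → decomposition product (k = 7.30 × 10⁻⁴ min⁻¹)

At 25 min the flask held 13% of its left-handed charge, far less than the 93% of its right-handed charge. Raising that left-handed fraction to the power one over 28.1 gives 3.46% of right-handed product, and the flask held 3.63%. In the neighbouring flask charged with 1.5 × 10⁻⁴ M of precatalyst, 4.39% of the left-handed charge remained at 25 min, the same power gives 5.26%, and that flask held 5.51%.

The readings are calculated on assumed constants; scatter was added.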